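By 25.0 min, when Thursday's feed of substrate into the flask of coupling partner has just ended, the substrate no longer adds up: 75.3% stands as substrate, 0.1% as target, and 24.6% is in neither column. So we keep the books on substrate, the limiting reagent, since even elm's charge of 0.050 M is less than the 0.100 M of coupling partner.

| flask | substrate | coupling partner | remark | time |
|---|---|---|---|---|
| Thursday's | 0.0024 M (fed, over 25 min) | 0.10 M | run made earlier; the fed solution adds 1.0 times the starting volume |  |
| Monday's | 0.042 M (fed, over 25 min) | 0.10 M | run made earlier; the fed solution adds 1.0 times the starting volume |  |
| maple | 0.0030 M (fed, over 25 min) | 0.100 M | the fed solution adds 1.0 times the starting volume | 3.0 h |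
| oak | 0.0060 M (fed, over 25 min) | 0.100 M | the fed solution adds 1.0 times the starting volume | 3.0 h |
| alder | 0.012 M (fed, over 25 min) | 0.100 M | the fed solution adds 1.0 times the starting volume | 3.0 h |
| birch | 0.025 M (fed, over 25 min) | 0.100 M | the fed solution adds 1.0 times the starting volume | 3.0 h |
| elm | 0.050 M (fed, over 25 min) | 0.100 M | the fed solution adds 1.0 times the starting volume | 3.0 h |

| run | time / min | target / % | substrate / % |
|---|---|---|---|
| Thursday's | 25.0 | 0.1 | 75.3 |
| Thursday's | 50.0 | 1.4 | 44.6 |
| Thursday's | 80.0 | 4.6 | 24.9 |
| Thursday's | 90.0 | 5.2 | 21.2 |
| Thursday's | 120 | 8.1 | 11.5 |
| Monday's | 12.0 | 0 | 40.2 |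
| Monday's | 30.0 | 0 | 69.3 |
| Monday's | 60.0 | 2.6 | 42.4 |
| Monday's | 90.0 | 4.5 | 26.4 |
| Monday's | 120 | 6.2 | 17.4 |

(scatter of a reading: 0.5 percentage points)

- every charge counts on the volume at the start, and the solution that is fed holds the whole dose
- "hardly changes" means that all values lie within two and a half points (for a concentration: within two and a half percent of the largest)
- percentages count the whole charge, also what has not yet gone in

- [target] at the end for maple, oak, alder, birch, elm, in this order
- how that number moves from the first to the last of them (falls, then rises / rises all the way / falls all the way / hardly changes / rises, then falls)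

The ledger has one entry for substrate, one for target, and a hidden share U, which is whatever those two readings leave over. On Thursday U grows from 54.0% at 50.0 min to 80.4% at 120 min, while target gains 6.7 percentage points. If target is paid out of U, the gain per time, over the mean of U, is a pace we can read. Thursday gives 8.11 h for the drain half-life T, the time in which U would halve at that pace with nothing added. Monday's readings from 60.0 min to 120 min, where U ends at 76.4%, give 12.6 h. Both are readings and carry the scatter of their points.

T is longer than the 3.0 h of the new flasks, so we hold U at its last reading and let it pay target until the end. Thursday's pace gives 15.0% of the charge, which we take for maple. Monday's pace gives 10.4%, which we take for elm, though elm's charge lies above Monday's. The feed doubles the volume, so our ends are 2.25 × 10⁻⁴ M and 0.00260 M, and the row should rise, since the charge grows by more than the percentage falls.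

The forecast, made separately, reads 2.200 × 10⁻⁴ M, 4.300 × 10⁻⁴ M, 8.200 × 10⁻⁴ M, 0.00151 M, 0.0024 M, and rises all the way: “The percentage yield falls, but the concentration still rises throughout.”

The flask gives 1.73 × 10⁻⁴ M, 3.45 × 10⁻⁴ M, 6.85 × 10⁻⁴ M, 0.00139 M, 0.00251 M, and rises all the way, so the forecast stands above it at maple and below it at elm.

    substrate + coupling partner → intermediate (k = 24.2 /M/h)
    coupling partner + target → over-reaction product (k = 6.95 /M/h)
    substrate + target → side product (k = 42.1 /M/h)
    intermediate → target (k = 0.0925 /h)

Maple's intermediate has a half-life of 7.5 h by its turning into target, longer than the 3.0 h of the run, and at 3.00 h maple holds 79.5% of its charge as intermediate against 11.5% as target. Carried on with our T, which was read on the whole of U and not on the intermediate, that pool is reckoned to come down to 7.91% at 30.0 h, where maple holds 6.85%; elm, from 73.4%, is reckoned the same way to come to 7.30%, and holds 6.69%.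

The earlier runs and the new flask stem from a simulated flask for an exercise; the scatter is artificial.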